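The data come from a simulation from invented constants, and the scatter is random.

The pitfall with a large charge of free base is to read excess as saturation, as if a base present in plenty could no longer set any rate.

| setting | south-west | winter | autumn | dawn |
|---|---|---|---|---|
| electrophile | 0.21 M | 0.21 M | 0.21 M | 0.21 M |
| free base | 3.9 equiv | 3.00 equiv | 6.00 equiv | 12.0 equiv |
| protonated nucleophile | 1 equiv | 1.00 equiv | 1.00 equiv | 1.00 equiv |
| remark | run made earlier |  |  |  |
| time |  | 10 d | 10 d | 10 d |

south-west run (percent of the electrophile charged)

| time / d | electrophile / % | target / % |
|---|---|---|
| 0.500 | 100 | 5 |
| 1.25 | 95 | 3 |
| 2.50 | 91 | 6 |
| 4.00 | 86 | 11 |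
| 5.00 | 79 | 16 |
| 8.00 | 75 | 21 |

(readings scatter by 2 percentage points)

- the analysis behind the earlier runs scatters by 2 percentage points, standard deviation
- on the list of suspects stand: electrophile + nucleophile -> acid set free + target; nucleophile + target -> over-reaction product; acid set free + free base <-> salt of the base; nucleophile + acid set free <-> protonated nucleophile; 2 nucleophile -> homo dimer
- no earlier run changes the charge of free base; that part of a forecast is a guess

1. part of the electrophile that has reacted at the end, winter
2. part of the electrophile that has reacted at the end, autumn
3. part of the electrophile that has reacted at the end, dawn
4. what raising the equivalents of free base from its lowest to its highest value here does to the part of the electrophile that has reacted (changes below 5 percentage points count as none) (it falls / no change / it rises)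

The south-west run has 75% of its electrophile left at 8.00 d. Define the electrophile lifetime (a pseudo-first-order lifetime) as the elapsed time divided by the natural logarithm of charged over left: 27.8 d, a reading that carries the scatter. The part reacted at a time is one minus the exponential of minus that time over the lifetime. No earlier run varies free base, so two chemists argue from this lifetime alone.

The first says that 3.9 equiv of free base against 1 equiv of protonated nucleophile already frees the nucleophile completely. The lifetime then stays as it is, and winter, autumn and dawn each reach 30.2% at 10 d.

The second says the exchange of protonated nucleophile and free base for nucleophile and salt of the base lies to the left. The product of nucleophile and salt then grows in step with free base, so nucleophile goes with the square root of free base and the lifetime with its inverse. That gives 31.7 d, 22.4 d and 15.9 d, hence 27.0%, 36.0% and 46.8%. I commit to these numbers.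

The forecast leans to the second side but stops lower at dawn: 28%, 34%, 40%, and it rises. In its words, “I take a value between the two cases, leaning towards a modest rise”.

The simulation gives 27.5%, 36.1% and 45.5%: it rises, by 18 percentage points.

    electrophile + nucleophile → acid set free + target (k = 0.00390 L mol⁻¹ min⁻¹)
    nucleophile + target → over-reaction product (k = 0.00220 L mol⁻¹ min⁻¹)
    acid set free + free base ⇌ salt of the base (K = 840 L mol⁻¹, k = 0.0200 L mol⁻¹ min⁻¹)
    nucleophile + acid set free ⇌ protonated nucleophile, settled at all times (K = 32000 L mol⁻¹)
    2 nucleophile → homo dimer (k = 0.00180 L mol⁻¹ min⁻¹)

From its result, dawn has a lifetime of 16.5 d, against 15.9 d from the root rule. That rule gives 14.5% reacted for dawn read at 2.5 d, where 15.8% stood. The main reason for the gap between dawn and winter is the difference in equivalents of free base: with winter's charge, dawn's 45.5% becomes 27.5%. Part of the reason for the rise is the reaction of acid set free with free base, both ways: struck out, the gap between dawn and winter falls from 18 points to 0 points. The first chemist's constant lifetime gives 97.3% at ten times the time, more than winter's 67.8% and dawn's 71.7%, but the answer of no change with free base holds there: the gap is 3.9 points, below the 5 points that counts as a change.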